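You cannot convert all the starting material in this flask: each molecule of target costs one of coupling partner, and the flask holds 1.20 M of it against 2.0 M of starting material. That makes coupling partner the limiting reagent, with a ceiling of 60.0 % on target before any rival takes a share.

| flask | starting material | second substrate | coupling partner | precatalyst | remark | time |
|---|---|---|---|---|---|---|
| cedar | 2 M | 1 M | 1.2 M | 2.6 mM | run made earlier |  |
| flask | 2.0 M | 1.00 M | 1.20 M | 5.2 mM |  | 30 h |

cedar run (percent of the starting material charged)

| time / h | starting material / % | target / % |
|---|---|---|
| 0.833 | 95.1 | 6.1 |
| 2.00 | 84.2 | 15.8 |
| 4.00 | 78.1 | 21.0 |
| 6.00 | 78.3 | 22.2 |

(readings scatter by 1 percentage point)

- steps thought possible: coupling partner + catalyst intermediate B -> free catalyst + second product; second substrate + free catalyst <-> catalyst intermediate B; coupling partner + precatalyst -> free catalyst + spent reagent; coupling partner + catalyst intermediate A -> free catalyst + target; starting material + free catalyst <-> catalyst intermediate A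
- the reaction counts as stopped when no species that holds the starting material changes by six tenths of a point or more over the second half of the time
- no earlier run changes the charge of precatalyst; that part of a forecast is a guess

* the state of affairs at 30 h: stopped, and by what, or still going (no working catalyst is left / the coupling partner has run out first / it is still moving / all of the starting material has reacted / forward and back rates have come level)
* share of the starting material used up at 30 h
* target at 30 h, in percent of the starting material charged

Free catalyst binds starting material reversibly as catalyst intermediate A and second substrate reversibly as catalyst intermediate B, and coupling partner turns A into target and B into second product, freeing the catalyst each time; it also turns precatalyst into free catalyst and spent reagent. The cedar run differs from this flask in one charge, since this flask has twice the precatalyst, 5.2 mM. In the cedar run target read 21.0 % after 4.00 h and 22.2 % after 6.00 h. That last reading is 0.444 M of target, which leaves 0.756 M of coupling partner for second product and so 24.4 % of the second substrate unreacted. This gives S = 5.62, the selectivity factor, the logarithm of the fraction of second substrate left divided by that of the fraction of starting material left. It is a reading with that reading's scatter, and it says second substrate takes coupling partner more readily than starting material, concentration for concentration.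

Both routes leave from the same free catalyst, so I expect the catalyst charge to cancel in S, though no earlier run tests this and it stays a guess. My own reckoning is then the same S and the same coupling partner, so target near 22.2 % in this flask; watch the coupling partner, not the clock. The forecast says the coupling partner has run out first, with 22.6 % converted and 22.4 % target, slightly above my figure, on the ground that “Doubling the precatalyst only speeds things up”.

The flask gives the coupling partner has run out first, with 22.0 % converted and 21.9 % target, and the forecast held.

    coupling partner + catalyst intermediate B → free catalyst + second product (k = 12.1 /M/min)
    second substrate + free catalyst ⇌ catalyst intermediate B (K = 1.85 /M, k = 57.9 /M/min)
    coupling partner + precatalyst → free catalyst + spent reagent (k = 0.0306 /M/min)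
    coupling partner + catalyst intermediate A → free catalyst + target (k = 11.4 /M/min)
    starting material + free catalyst ⇌ catalyst intermediate A (K = 0.420 /M, k = 4.83 /M/min)

This flask stopped for want of coupling partner, 0 % of it left at 30.0 h, and its own end reads S = 5.81. With the coupling partner held level, the same flask converts 100 % of its starting material instead of 22.0 %. S can then be carried to the neighbour flask with 0.48 M of coupling partner, as a reckoning to set beside what that neighbour did. Target's share, starting material over starting material plus S times second substrate, is 26.2 % at the charges, giving 6.30 %; the mean concentrations this implies, 1.94 M and 0.823 M, put back in, give 7.08 %, and that neighbour stopped at 7.36 % target with 0 % of its coupling partner left.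

The readings were computed for substances that don't exist; scatter was added.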